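**Retrosynthetic overview**
1. Target 17 ← bis-silyl ether 16 ← flavan-4-ol 15. The C4 carbonyl is unveiled only in the penultimate step, so C2 cannot racemise by ring opening during the base-mediated steps.
2. Side chains: the (E)-dienyl group by Suzuki coupling at the C5' bromide (15 ← 12 + 14); the prenyl group by cross-metathesis of the C3' allyl group (12 ← 11).
3. Ring C (key disconnection): C3–C4 and O1–C2 are cut together, an oxa-[4+2] retron. This leads to the 4-methoxy ortho-quinone methide 9 of ring A (from salicylaldehyde 2 via acetal 8) and the ring B styrene 7, joined under a chiral Brønsted acid that sets C2.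
4. Enabling feature: in ring A the oxygen O1 on C8a is ortho to C4a, which carries C4. With C4 at the aldehyde (acetal) level, O1–C8a–C4a–C4 becomes a 1-oxadiene on loss of methanol, and C2=C3 is the vinyl group of a styrene whose anisole ring stabilises positive charge at C2.
5. Ring order: rings A and B are bought as benzaldehydes 1 and 3; ring C is the only ring formed (step 6).

Key step: step 6

Assumption: the catalyst is taken in whichever hand gives the (2S) series in step 6, and the C4 centre of 10, 11, 12 and 15 is drawn 2,4-trans (pseudo-axial oxygen next to the 5-silyloxy group), which is of no consequence because C4 ends as the carbonyl carbon.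

**Route**

Step 1
Reactants: 1 2,4,6-trihydroxybenzaldehyde
Product: 2 2-hydroxy-4,6-bis(triisopropylsilyloxy)benzaldehyde
Conditions: TIPSCl (2.1 equiv), imidazole (4 equiv), DMF, 0 °C to rt
Reagents that add atoms: triisopropylsilyl chloride, CC(C)[Si](Cl)(C(C)C)C(C)C
Why: Chemoselective O-silylation: the para OH and one ortho OH react, whereas the second ortho OH, locked in a hydrogen bond to the formyl oxygen, stays free and is the phenol later needed for the quinone methide.

Step 2
Reactants: 3 3-bromo-4-hydroxybenzaldehyde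
Product: 4 4-(allyloxy)-3-bromobenzaldehyde
Conditions: allyl bromide (1.2 equiv), K2CO3 (1.5 equiv), acetone, reflux
Reagents that add atoms: allyl bromide, C=CCBr
Why: Williamson ether synthesis on the acidic para-formyl phenol with an allylic bromide.

Step 3
Reactants: 4 4-(allyloxy)-3-bromobenzaldehyde
Product: 5 3-allyl-5-bromo-4-hydroxybenzaldehyde
Conditions: N,N-diethylaniline, 200 °C, sealed tube
Reagents that add atoms: none
Why: Aromatic Claisen rearrangement ([3,3]-sigmatropic shift, then tautomerisation) should deliver the allyl group to the only free ortho position, the other being blocked by bromine.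

Step 4
Reactants: 5 3-allyl-5-bromo-4-hydroxybenzaldehyde
Product: 6 3-allyl-5-bromo-4-methoxybenzaldehyde
Conditions: MeI (1.5 equiv), K2CO3 (2 equiv), DMF, rt
Reagents that add atoms: iodomethane, CI
Why: Williamson O-methylation of the hindered but acidic phenol installs the 4'-methoxy group of the target and removes the phenol before the acid-catalysed key step.

Step 5
Reactants: 6 3-allyl-5-bromo-4-methoxybenzaldehyde
Product: 7 1-allyl-3-bromo-2-methoxy-5-vinylbenzene
Conditions: Ph3PCH3Br (1.3 equiv), KOtBu (1.25 equiv), THF, 0 °C to rt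
Reagents that add atoms: methyltriphenylphosphonium bromide, C[P+](c1ccccc1)(c1ccccc1)c1ccccc1.[Br-]
Why: Wittig methylenation of the aryl aldehyde should give the styrene, the slight deficit of base relative to the phosphonium salt guarding against allyl-to-propenyl isomerisation.

Step 6
Reactants: 2 2-hydroxy-4,6-bis(triisopropylsilyloxy)benzaldehyde (1.3 equiv); 7 1-allyl-3-bromo-2-methoxy-5-vinylbenzene
Product: 10 (2S,4R)-2-(3-allyl-5-bromo-4-methoxyphenyl)-4-methoxy-5,7-bis(triisopropylsilyloxy)chromane, via dimethyl acetal 8 (not isolated), via ortho-quinone methide 9 (not isolated)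
Conditions: HC(OMe)3 (1.5 equiv), TRIP N-triflylphosphoramide [3,3'-bis(2,4,6-triisopropylphenyl)-1,1'-binaphthyl-2,2'-diyl N-(trifluoromethylsulfonyl)phosphoramide] (5 mol %; enantiomer chosen for the (2S)-chromane), 5 Å MS, toluene, −20 to 0 °C
Reagents that add atoms: trimethyl orthoformate, COC(OC)OC
Why: Proposed new method: the acid converts 2 and the orthoformate into acetal 8, which loses methanol to the 4-methoxy ortho-quinone methide 9 (O-protonated, it is the aryl(methoxy)carbenium ion paired with the chiral phosphoramide anion); the CH2 terminus of the vinyl group of 7 bonds to the methide carbon (C3–C4) and the quinone methide oxygen closes on the benzylic carbon (O1–C2) in an asynchronous inverse-electron-demand oxa-[4+2] cycloaddition. The closest known reaction types are the achiral acid-catalysed three-component synthesis of 4-alkoxychromans from salicylaldehydes, orthoformates and styrenes, the chiral N-triflylphosphoramide-catalysed [4+2] cycloaddition of ortho-quinone methides with styrenes, and the chiral-acid-catalysed intramolecular [4+2] cycloaddition of acetal-derived alkoxy ortho-quinone methides; new is their union in an intermolecular enantioselective reaction of an alkoxy ortho-quinone methide with a simple styrene. Ring C is the only ring closed and it closes as the six-membered ring of the [4+2] event, C–C bond formation leading and the O–C bond following inside the contact ion pair. The C2 stereocentre is set by the catalyst, whose anion is hydrogen-bonded to the quinone methide oxygen and whose 3,3'-aryl groups leave one face of the oxadiene open to the styrene; the C4 centre formed with it is under substrate control and is erased in step 11. The step needs regioselectivity (oxygen to the aryl-bearing carbon, secured by benzylic stabilisation of positive charge at C2 by the anisole ring), chemoselectivity (vinyl over allyl, secured by conjugation of the vinyl group with the arene) and suppression of Friedel–Crafts attack on the electrophile by ring A (secured by the two bulky silyl ethers that flank its free ring positions).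

Step 7
Reactants: 10 (2S,4R)-2-(3-allyl-5-bromo-4-methoxyphenyl)-4-methoxy-5,7-bis(triisopropylsilyloxy)chromane
Product: 11 (2S,4R)-2-(3-allyl-5-bromo-4-methoxyphenyl)-5,7-bis(triisopropylsilyloxy)chroman-4-ol
Conditions: PPTS (0.1 equiv), THF/H2O (4:1), rt
Reagents that add atoms: water, O
Why: SN1 solvolysis: the 2,4,6-trioxygenated benzylic ether should ionise under mild acid and water should capture the C4 cation, while the far less stabilised C2–O1 bond is untouched, so C2 keeps its configuration.

Step 8
Reactants: 11 (2S,4R)-2-(3-allyl-5-bromo-4-methoxyphenyl)-5,7-bis(triisopropylsilyloxy)chroman-4-ol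
Product: 12 (2S,4R)-2-[3-bromo-4-methoxy-5-(3-methylbut-2-enyl)phenyl]-5,7-bis(triisopropylsilyloxy)chroman-4-ol
Conditions: second-generation Grubbs catalyst RuCl2(=CHPh)(PCy3)(H2IMes) (5 mol %), 2-methyl-2-butene/CH2Cl2 (1:1), 40 °C, sealed tube
Reagents that add atoms: 2-methyl-2-butene, CC=C(C)C
Why: Olefin cross-metathesis of the terminal allyl alkene with excess 2-methyl-2-butene should give the prenyl group (no alkene geometry arises), and the aryl bromide, silyl ethers and free benzylic alcohol are tolerated.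

Step 9
Reactants: 13 2-methylbut-1-en-3-yne
Product: 14 2-[(1E)-3-methylbuta-1,3-dienyl]-4,4,5,5-tetramethyl-1,3,2-dioxaborolane
Conditions: pinacolborane (1.1 equiv), Cp2Zr(H)Cl (5 mol %), Et3N (10 mol %), CH2Cl2, sealed tube, rt to 40 °C
Reagents that add atoms: pinacolborane, CC1(C)OBOC1(C)C
Why: Cp2Zr(H)Cl-catalysed hydroboration of the terminal alkyne: syn addition with boron at the terminal carbon should give the (E)-dienylboronate, the 1,1-disubstituted alkene being much less reactive.

Step 10
Reactants: 12 (2S,4R)-2-[3-bromo-4-methoxy-5-(3-methylbut-2-enyl)phenyl]-5,7-bis(triisopropylsilyloxy)chroman-4-ol; 14 2-[(1E)-3-methylbuta-1,3-dienyl]-4,4,5,5-tetramethyl-1,3,2-dioxaborolane (1.5 equiv)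
Product: 15 (2S,4R)-2-[4-methoxy-3-[(1E)-3-methylbuta-1,3-dienyl]-5-(3-methylbut-2-enyl)phenyl]-5,7-bis(triisopropylsilyloxy)chroman-4-ol
Conditions: Pd(dppf)Cl2 (5 mol %), K3PO4 (3 equiv), 1,4-dioxane/H2O (5:1), 70 °C
Reagents that add atoms: none
Why: Suzuki–Miyaura coupling (oxidative addition of the aryl bromide to zerovalent palladium, transmetalation, reductive elimination) proceeds with retention of the (E)-alkene geometry, and because no carbonyl is present yet the basic conditions cannot epimerise C2.

Step 11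
Reactants: 15 (2S,4R)-2-[4-methoxy-3-[(1E)-3-methylbuta-1,3-dienyl]-5-(3-methylbut-2-enyl)phenyl]-5,7-bis(triisopropylsilyloxy)chroman-4-ol
Product: 16 (2S)-2-[4-methoxy-3-[(1E)-3-methylbuta-1,3-dienyl]-5-(3-methylbut-2-enyl)phenyl]-5,7-bis(triisopropylsilyloxy)chroman-4-one
Conditions: Dess–Martin periodinane (1.3 equiv), NaHCO3 (5 equiv), CH2Cl2, 0 °C to rt
Reagents that add atoms: none
Why: Dess–Martin oxidation of the secondary benzylic alcohol to the aryl ketone under bicarbonate buffering removes the C4 stereocentre and is compatible with the diene, the prenyl group and the silyl ethers.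

Step 12
Reactants: 16 (2S)-2-[4-methoxy-3-[(1E)-3-methylbuta-1,3-dienyl]-5-(3-methylbut-2-enyl)phenyl]-5,7-bis(triisopropylsilyloxy)chroman-4-one
Product: 17 (2S)-5,7-dihydroxy-2-[4-methoxy-3-[(1E)-3-methylbuta-1,3-dienyl]-5-(3-methylbut-2-enyl)phenyl]chroman-4-one
Conditions: Bu4NF (2.5 equiv), AcOH (3 equiv), THF, 0 °C
Reagents that add atoms: none
Why: Fluoride cleavage of the two aryl silyl ethers, with acetic acid buffering to keep phenoxide and enolate concentrations low so that the flavanone should not racemise by retro-oxa-Michael ring opening.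

**Compound list**

1 | 2,4,6-trihydroxybenzaldehyde | O=Cc1c(O)cc(O)cc1O | starting material
2 | 2-hydroxy-4,6-bis(triisopropylsilyloxy)benzaldehyde | O=Cc1c(O)cc(O[Si](C(C)C)(C(C)C)C(C)C)cc1O[Si](C(C)C)(C(C)C)C(C)C | intermediate
3 | 3-bromo-4-hydroxybenzaldehyde | O=Cc1ccc(O)c(Br)c1 | starting material
4 | 4-(allyloxy)-3-bromobenzaldehyde | C=CCOc1ccc(C=O)cc1Br | intermediate
5 | 3-allyl-5-bromo-4-hydroxybenzaldehyde | C=CCc1cc(C=O)cc(Br)c1O | intermediate
6 | 3-allyl-5-bromo-4-methoxybenzaldehyde | C=CCc1cc(C=O)cc(Br)c1OC | intermediate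
7 | 1-allyl-3-bromo-2-methoxy-5-vinylbenzene | C=CCc1cc(C=C)cc(Br)c1OC | intermediate
8 | 2-(dimethoxymethyl)-3,5-bis(triisopropylsilyloxy)phenol | COC(OC)c1c(O)cc(O[Si](C(C)C)(C(C)C)C(C)C)cc1O[Si](C(C)C)(C(C)C)C(C)C | intermediate
9 | (6E)-6-(methoxymethylidene)-3,5-bis(triisopropylsilyloxy)cyclohexa-2,4-dien-1-one (drawn E; the geometry is mobile through the O-protonated form) | CO/C=C1/C(=O)C=C(O[Si](C(C)C)(C(C)C)C(C)C)C=C1O[Si](C(C)C)(C(C)C)C(C)C | intermediate
10 | (2S,4R)-2-(3-allyl-5-bromo-4-methoxyphenyl)-4-methoxy-5,7-bis(triisopropylsilyloxy)chromane | C=CCc1cc([C@@H]2C[C@@H](OC)c3c(O[Si](C(C)C)(C(C)C)C(C)C)cc(O[Si](C(C)C)(C(C)C)C(C)C)cc3O2)cc(Br)c1OC | intermediate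
11 | (2S,4R)-2-(3-allyl-5-bromo-4-methoxyphenyl)-5,7-bis(triisopropylsilyloxy)chroman-4-ol | C=CCc1cc([C@@H]2C[C@@H](O)c3c(O[Si](C(C)C)(C(C)C)C(C)C)cc(O[Si](C(C)C)(C(C)C)C(C)C)cc3O2)cc(Br)c1OC | intermediate
12 | (2S,4R)-2-[3-bromo-4-methoxy-5-(3-methylbut-2-enyl)phenyl]-5,7-bis(triisopropylsilyloxy)chroman-4-ol | CC(C)=CCc1cc([C@@H]2C[C@@H](O)c3c(O[Si](C(C)C)(C(C)C)C(C)C)cc(O[Si](C(C)C)(C(C)C)C(C)C)cc3O2)cc(Br)c1OC | intermediate
13 | 2-methylbut-1-en-3-yne | C=C(C)C#C | starting material
14 | 2-[(1E)-3-methylbuta-1,3-dienyl]-4,4,5,5-tetramethyl-1,3,2-dioxaborolane | C=C(C)/C=C/B1OC(C)(C)C(C)(C)O1 | intermediate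
15 | (2S,4R)-2-[4-methoxy-3-[(1E)-3-methylbuta-1,3-dienyl]-5-(3-methylbut-2-enyl)phenyl]-5,7-bis(triisopropylsilyloxy)chroman-4-ol | C=C(C)/C=C/c1cc([C@@H]2C[C@@H](O)c3c(O[Si](C(C)C)(C(C)C)C(C)C)cc(O[Si](C(C)C)(C(C)C)C(C)C)cc3O2)cc(CC=C(C)C)c1OC | intermediate
16 | (2S)-2-[4-methoxy-3-[(1E)-3-methylbuta-1,3-dienyl]-5-(3-methylbut-2-enyl)phenyl]-5,7-bis(triisopropylsilyloxy)chroman-4-one | C=C(C)/C=C/c1cc([C@@H]2CC(=O)c3c(O[Si](C(C)C)(C(C)C)C(C)C)cc(O[Si](C(C)C)(C(C)C)C(C)C)cc3O2)cc(CC=C(C)C)c1OC | intermediate
17 | (2S)-5,7-dihydroxy-2-[4-methoxy-3-[(1E)-3-methylbuta-1,3-dienyl]-5-(3-methylbut-2-enyl)phenyl]chroman-4-one | C=C(C)/C=C/c1cc([C@@H]2CC(=O)c3c(O)cc(O)cc3O2)cc(CC=C(C)C)c1OC | target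

**Step count and risks**

Total step count: 12. Longest linear sequence: 10 steps (3 → 4 → 5 → 6 → 7 → 10 → 11 → 12 → 15 → 16 → 17).

Steps most likely to fail:

Step 6. The silyloxy-stabilised quinone methide may react too slowly with the only moderately nucleophilic styrene, or a stepwise cationic pathway may escape the chiral anion and erode the enantioselectivity. The fallback uses known chemistry. It sets out from 2 and 7 and runs the same three-component cycloaddition without asymmetric induction under Sc(OTf)3 catalysis (through 8 and 9), which should give the racemic 2,4-trans 4-methoxyflavan F1. PPTS in wet THF should then give the racemic flavan-4-ol F2, and Dess–Martin oxidation the racemic flavanone F3. A kinetic resolution by asymmetric transfer hydrogenation follows, with the enantiomer of RuCl(p-cymene)(TsDPEN) that reduces the (2S)-ketone faster, in HCO2H/Et3N. It should reduce only that enantiomer to the cis-(2S,4S)-flavan-4-ol F4 and leave the (2R)-flavanone F5, which can be racemised with DBU by ring opening and recycled. F4 is the C4 epimer of 11; under the conditions of step 7 it should equilibrate at C4 to 11, where the route is rejoined.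

Step 7. The C4 cation may lose a proton from C3 (elimination to the flav-3-ene) or alkylate a second molecule instead of being captured by water. The fallback sets out from 10 and cleaves the benzylic methyl ether oxidatively with DDQ in wet CH2Cl2 (hydride abstraction at C4, collapse of the hemiketal), which should give the (2S)-flavanone F6 directly. F6 is prenylated by the cross-metathesis of step 8 to the (2S)-prenyl bromo flavanone F7. Because C2 is now epimerisable, the diene is attached without base by Stille coupling with (E)-tributyl(3-methylbuta-1,3-dienyl)stannane F8 (from 13 with Bu3SnH and AIBN) under Pd(PPh3)4 in toluene at 100 °C. This should give 16, where the route is rejoined.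

Step 10. The dienylboronate may protodeboronate or polymerise, oxidative addition at the bromide next to the methoxy group may be slow, or the silyl ethers may be lost under aqueous base. The fallback sets out from 12 and builds the diene in two stages. A Mizoroki–Heck reaction with 2-methylbut-3-en-2-ol (Pd(OAc)2, P(o-tol)3, Et3N, DMF, 100 °C) should give the (E)-allylic tertiary alcohol, diol F9. Dess–Martin oxidation, which touches only the secondary benzylic alcohol, should give the hydroxy ketone F10. Neutral dehydration of the tertiary allylic alcohol with Burgess reagent (benzene, 50 °C) should give 16, where the route is rejoined.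

**Further compounds**

F1 | step 6 | racemic 2,4-trans-2-(3-allyl-5-bromo-4-methoxyphenyl)-4-methoxy-5,7-bis(triisopropylsilyloxy)chromane | C=CCc1cc(C2CC(OC)c3c(O[Si](C(C)C)(C(C)C)C(C)C)cc(O[Si](C(C)C)(C(C)C)C(C)C)cc3O2)cc(Br)c1OC
F2 | step 6 | racemic 2,4-trans-2-(3-allyl-5-bromo-4-methoxyphenyl)-5,7-bis(triisopropylsilyloxy)chroman-4-ol | C=CCc1cc(C2CC(O)c3c(O[Si](C(C)C)(C(C)C)C(C)C)cc(O[Si](C(C)C)(C(C)C)C(C)C)cc3O2)cc(Br)c1OC
F3 | step 6 | racemic 2-(3-allyl-5-bromo-4-methoxyphenyl)-5,7-bis(triisopropylsilyloxy)chroman-4-one | C=CCc1cc(C2CC(=O)c3c(O[Si](C(C)C)(C(C)C)C(C)C)cc(O[Si](C(C)C)(C(C)C)C(C)C)cc3O2)cc(Br)c1OC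
F4 | step 6 | (2S,4S)-2-(3-allyl-5-bromo-4-methoxyphenyl)-5,7-bis(triisopropylsilyloxy)chroman-4-ol (2,4-cis) | C=CCc1cc([C@@H]2C[C@H](O)c3c(O[Si](C(C)C)(C(C)C)C(C)C)cc(O[Si](C(C)C)(C(C)C)C(C)C)cc3O2)cc(Br)c1OC
F5 | step 6 | (2R)-2-(3-allyl-5-bromo-4-methoxyphenyl)-5,7-bis(triisopropylsilyloxy)chroman-4-one | C=CCc1cc([C@H]2CC(=O)c3c(O[Si](C(C)C)(C(C)C)C(C)C)cc(O[Si](C(C)C)(C(C)C)C(C)C)cc3O2)cc(Br)c1OC
F6 | step 7 | (2S)-2-(3-allyl-5-bromo-4-methoxyphenyl)-5,7-bis(triisopropylsilyloxy)chroman-4-one | C=CCc1cc([C@@H]2CC(=O)c3c(O[Si](C(C)C)(C(C)C)C(C)C)cc(O[Si](C(C)C)(C(C)C)C(C)C)cc3O2)cc(Br)c1OC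
F7 | step 7 | (2S)-2-[3-bromo-4-methoxy-5-(3-methylbut-2-enyl)phenyl]-5,7-bis(triisopropylsilyloxy)chroman-4-one | CC(C)=CCc1cc([C@@H]2CC(=O)c3c(O[Si](C(C)C)(C(C)C)C(C)C)cc(O[Si](C(C)C)(C(C)C)C(C)C)cc3O2)cc(Br)c1OC
F8 | step 7 | (E)-tributyl(3-methylbuta-1,3-dienyl)stannane | C=C(C)/C=C/[Sn](CCCC)(CCCC)CCCC
F9 | step 10 | (2S,4R)-2-[3-[(1E)-3-hydroxy-3-methylbut-1-enyl]-4-methoxy-5-(3-methylbut-2-enyl)phenyl]-5,7-bis(triisopropylsilyloxy)chroman-4-ol | CC(C)(O)/C=C/c1cc([C@@H]2C[C@@H](O)c3c(O[Si](C(C)C)(C(C)C)C(C)C)cc(O[Si](C(C)C)(C(C)C)C(C)C)cc3O2)cc(CC=C(C)C)c1OC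
F10 | step 10 | (2S)-2-[3-[(1E)-3-hydroxy-3-methylbut-1-enyl]-4-methoxy-5-(3-methylbut-2-enyl)phenyl]-5,7-bis(triisopropylsilyloxy)chroman-4-one | CC(C)(O)/C=C/c1cc([C@@H]2CC(=O)c3c(O[Si](C(C)C)(C(C)C)C(C)C)cc(O[Si](C(C)C)(C(C)C)C(C)C)cc3O2)cc(CC=C(C)C)c1OC
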